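**Retrosynthetic overview**
- Target ⇐ (13Z)-labda-8,13-diene-6β,7α,15-triol by selective 7,15-diacetylation ⇐ 9-vinyl diene-diol + (Z)-3-iodobut-2-en-1-ol (hydroboration / B-alkyl Suzuki, C12–C13).
- 6β,7α-Diol ⇐ 7α-hydroxy-8-en-6-one (hydride from the α face) ⇐ 7-en-6-one by γ-deprotonation at C9 and α-oxygenation at C7.
- trans-Decalone ⇐ monocyclic cyclohexanone by cation–enol closure of ring A (C4–C5); ring A is formed last.
- Cyclohexanone (ring B) ⇐ cyclopentanone by one-carbon ring expansion: 1,2-shift of C8 onto a carbenoid carbon inserts C7. Ring B is kept five-membered until then so that C9 is β and C8 is α to the C6 carbonyl.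
- Cyclopentanone ⇐ 4,4-disubstituted cyclopentenone (vinyl cuprate, MeI) ⇐ 3-methylcyclopentenone + homoprenyl Grignard (asymmetric conjugate addition sets C10).

Assumption: the SMILES is read as (13Z)-6β-hydroxylabda-8,13-diene-7α,15-diyl diacetate with 5S,6S,7S,10S; labdane numbering is used in the explanations.

**Step 1**
Reactants: 1 3-methylcyclopent-2-en-1-one; 2 5-bromo-2-methylpent-2-ene
Product: 5 (R)-3-methyl-3-(4-methylpent-3-en-1-yl)cyclopentan-1-one, via Grignard reagent 3 (not isolated), via magnesium enolate 4 (not isolated)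
Conditions: 2, Mg, Et2O, 35 °C; then 1, Cu(OTf)2 (3 mol %), chiral C2-symmetric N,N′-diaryl-4,5-diphenylimidazolinium tetrafluoroborate (4 mol %, the enantiomer that gives R), Et2O, −30 °C; 1 M HCl
Reagents that add atoms: none
Why: Copper-catalysed asymmetric conjugate addition of a Grignard reagent to a β-methyl cycloalkenone with a chiral NHC ligand builds the all-carbon quaternary centre (C10), the ligand controlling the enone face; ee may need upgrading for this five-membered enone.

**Step 2**
Reactants: 5
Product: 6 (S)-4-methyl-4-(4-methylpent-3-en-1-yl)cyclopent-2-en-1-one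
Conditions: IBX (2.0 equiv), PhF/DMSO (2:1), 70 °C
Reagents that add atoms: none
Why: IBX dehydrogenation of a ketone; only the α-carbon remote from the quaternary centre has a β-hydrogen, so one enone regioisomer forms and C10 is untouched.

**Step 3**
Reactants: 6; 7 vinylmagnesium bromide
Product: 9 (2S,3S,4S)-2,4-dimethyl-4-(4-methylpent-3-en-1-yl)-3-vinylcyclopentan-1-one, via magnesium enolate 8 (not isolated)
Conditions: 7 (1.5 equiv), CuBr·SMe2 (10 mol %), THF, −40 °C; then MeI (5 equiv), DMPU, −40 → 23 °C
Reagents that add atoms: iodomethane, CI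
Why: Copper-catalysed conjugate addition followed by enolate alkylation (three-component coupling): vinyl adds at C9 anti to the larger homoprenyl group and MeI alkylates C8 trans to the vinyl group; C8 and C9 both become sp2 later, so minor epimers converge.

**Step 4**
Reactants: 9
Product: 12 (3R,4S,5S)-3,5-dimethyl-5-(4-methylpent-3-en-1-yl)-4-vinylcyclohexan-1-one, via lithium carbinolate 10 (not isolated), via lithium enolate 11 (not isolated)
Conditions: CH2Br2 (1.5 equiv), lithium 2,2,6,6-tetramethylpiperidide (LiTMP, 1.4 equiv), THF, −78 °C; then n-BuLi (2.5 equiv), −78 → 0 °C; 1 M HCl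
Reagents that add atoms: dibromomethane, BrCBr
Why: β-Oxido carbenoid ring enlargement (Taguchi–Yamamoto–Nozaki): LiCHBr2 adds to the carbonyl, Br/Li exchange gives the carbenoid, and the more substituted α-carbon (C8, CHMe, rather than the C5 methylene) undergoes the 1,2-shift with retention, inserting C7 between C6 and C8.

**Step 5**
Reactants: 12
Product: 13 (3R,4S,4aR,8aS)-4-ethenyl-3,4a,8,8-tetramethyloctahydronaphthalen-1(2H)-one
Conditions: HNTf2 (10 mol %), HFIP/CH2Cl2 (1:4), 0 → 23 °C
Reagents that add atoms: none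
Why: Proposed new method: Brønsted-acid-catalysed intramolecular Markovnikov α-tert-alkylation (hydroalkylation) of an unactivated ketone; HNTf2 in HFIP reversibly protonates the trisubstituted alkene to the tertiary C4 cation and catalyses enolisation, only the C5 enol can reach the cation through a six-membered chair transition state (the C7 enol, the carbonyl oxygen and the vinyl group would need seven- or eight-membered rings, and the carbonyl-ene adduct forms reversibly), C–C bond formation is irreversible and proton loss turns the acid over, and C5 equilibrates through the enol to the trans-fused ketone with 8α-methyl and 9β-vinyl equatorial (sets 5S); closest known reaction types are the Reetz α-tert-alkylation of silyl enol ethers with tert-alkyl chlorides and TiCl4, enol-derivative-terminated cation–olefin cyclisations, and gold- or palladium-catalysed intramolecular hydroalkylation of alkenes with simple ketones.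

**Step 6**
Reactants: 13
Product: 15 (4S,4aR,8aS)-4-ethenyl-3,4a,8,8-tetramethyl-4a,5,6,7,8,8a-hexahydronaphthalen-1(4H)-one, via silyl enol ether 14 (not isolated)
Conditions: LiN(iPr)2, TMSCl, THF, −78 °C; then Pd(OAc)2 (1.05 equiv), MeCN, 23 °C
Reagents that add atoms: none
Why: Saegusa–Ito oxidation: kinetic deprotonation occurs at the C7 methylene (C5 is a hindered methine between two quaternary carbons) and β-hydride elimination can only give the C7=C8 enone, under neutral conditions that do not move the vinyl group.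

**Step 7**
Reactants: 15
Product: 17 (2S,4aS,8aS)-4-ethenyl-2-hydroxy-3,4a,8,8-tetramethyl-4a,5,6,7,8,8a-hexahydronaphthalen-1(2H)-one, via potassium trienolate 16 (not isolated)
Conditions: KN(SiMe3)2 (1.05 equiv), THF, −78 → −30 °C; then 2-(phenylsulfonyl)-3-phenyloxaziridine, −78 °C; AcOH
Reagents that add atoms: 2-(phenylsulfonyl)-3-phenyloxaziridine, O=S(=O)(c1ccccc1)N1OC1c1ccccc1
Why: γ-Deprotonation of the doubly allylic axial C9–H gives the fully conjugated trienolate, and Davis oxaziridine α-hydroxylation at C7 by axial attack on the α face forms the tetrasubstituted C8=C9 alkene and the 7α-hydroxyl (7S).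

**Step 8**
Reactants: 17
Product: 18 (1S,2S,4aS,8aS)-4-ethenyl-3,4a,8,8-tetramethyl-1,2,4a,5,6,7,8,8a-octahydronaphthalene-1,2-diol
Conditions: NaBH4, CeCl3·7H2O, MeOH, −40 → 0 °C
Reagents that add atoms: none
Why: Luche-type hydride reduction: the β face of C6 is blocked by the two syn-axial methyls (on C10 and 4β), so hydride enters from the α face, helped by delivery from the 7α-alkoxyborohydride, giving the axial 6β-hydroxyl (6S) of the trans-diaxial diol.

**Step 9**
Reactants: 19 but-2-yn-1-ol
Product: 21 (Z)-3-iodobut-2-en-1-ol, via cyclic alkenylaluminate 20 (not isolated)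
Conditions: NaAlH2(OCH2CH2OMe)2, Et2O, 0 → 23 °C; then I2, THF, −78 °C; H2O
Reagents that add atoms: iodine, II
Why: Alkoxide-directed trans-hydroalumination of a propargylic alcohol places aluminium at C3 cis to the CH2O group, and iodinolysis with retention gives the Z vinyl iodide.

**Step 10**
Reactants: 18; 21
Product: 23 (13Z)-labda-8,13-diene-6β,7α,15-triol, via alkylborane 22 (not isolated)
Conditions: 9-BBN dimer (1.6 equiv), THF, 23 °C; then 21 (1.2 equiv), Pd(dppf)Cl2 (5 mol %), AsPh3 (10 mol %), Cs2CO3 (3 equiv), DMF/H2O, 23 °C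
Reagents that add atoms: none
Why: Anti-Markovnikov hydroboration of the terminal vinyl group (the tetrasubstituted alkene is inert) and B-alkyl Suzuki–Miyaura coupling with retention of the Z geometry form C12–C13.

**Step 11**
Reactants: 23
Product: 24 (13Z)-6β-hydroxylabda-8,13-diene-7α,15-diyl diacetate (5S,6S,7S,10S; the target)
Conditions: Ac2O (2.3 equiv), pyridine, DMAP (5 mol %), CH2Cl2, 0 °C
Reagents that add atoms: acetic anhydride, CC(=O)OC(C)=O
Why: Selective acylation: the primary allylic 15-OH and the 7α-OH are acetylated, while the 6β-OH, 1,3-diaxial to the C10 and 4β methyls, is too hindered to react under these conditions.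

**Compound list**
1 | 3-methylcyclopent-2-en-1-one | CC1=CC(=O)CC1 | starting material
2 | 5-bromo-2-methylpent-2-ene | CC(C)=CCCBr | starting material
3 | (4-methylpent-3-en-1-yl)magnesium bromide | CC(C)=CCC[Mg]Br | intermediate (not isolated)
4 | bromomagnesium enolate of 5 (C1=C2 enolate, toward the quaternary carbon) | CC(C)=CCC[C@]1(C)CCC(O[Mg]Br)=C1 | intermediate (not isolated)
5 | (R)-3-methyl-3-(4-methylpent-3-en-1-yl)cyclopentan-1-one | CC(C)=CCC[C@]1(C)CCC(=O)C1 | intermediate
6 | (S)-4-methyl-4-(4-methylpent-3-en-1-yl)cyclopent-2-en-1-one | CC(C)=CCC[C@]1(C)C=CC(=O)C1 | intermediate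
7 | vinylmagnesium bromide | C=C[Mg]Br | starting material
8 | bromomagnesium enolate from vinyl addition to 6 | C=C[C@H]1C=C(O[Mg]Br)C[C@]1(C)CCC=C(C)C | intermediate (not isolated)
9 | (2S,3S,4S)-2,4-dimethyl-4-(4-methylpent-3-en-1-yl)-3-vinylcyclopentan-1-one (vinyl cis to the ring methyl on C4, 2-methyl trans to vinyl) | C=C[C@H]1[C@H](C)C(=O)C[C@]1(C)CCC=C(C)C | intermediate
10 | lithium 1-(dibromomethyl)cyclopentan-1-olate adduct of 9 (both carbinol epimers) | C=C[C@H]1[C@H](C)C([O-])(C(Br)Br)C[C@]1(C)CCC=C(C)C.[Li+] | intermediate (not isolated)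
11 | lithium enolate of 12 (C1=C2 enolate) | C=C[C@H]1[C@H](C)C=C([O-])C[C@]1(C)CCC=C(C)C.[Li+] | intermediate (not isolated)
12 | (3R,4S,5S)-3,5-dimethyl-5-(4-methylpent-3-en-1-yl)-4-vinylcyclohexan-1-one | C=C[C@H]1[C@H](C)CC(=O)C[C@]1(C)CCC=C(C)C | intermediate
13 | (3R,4S,4aR,8aS)-4-ethenyl-3,4a,8,8-tetramethyloctahydronaphthalen-1(2H)-one (trans-fused; 8α-methyl, 9β-vinyl in labdane numbering) | C=C[C@H]1[C@H](C)CC(=O)[C@H]2C(C)(C)CCC[C@]12C | intermediate
14 | trimethylsilyl enol ether of 13 (C6=C7 in labdane numbering) | C=C[C@H]1[C@H](C)C=C(O[Si](C)(C)C)[C@H]2C(C)(C)CCC[C@]12C | intermediate (not isolated)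
15 | (4S,4aR,8aS)-4-ethenyl-3,4a,8,8-tetramethyl-4a,5,6,7,8,8a-hexahydronaphthalen-1(4H)-one | C=C[C@H]1C(C)=CC(=O)[C@H]2C(C)(C)CCC[C@]12C | intermediate
16 | potassium trienolate of 15 (O–C6=C7–C8=C9–CH=CH2) | C=CC1=C(C)C=C([O-])[C@H]2C(C)(C)CCC[C@]12C.[K+] | intermediate (not isolated)
17 | (2S,4aS,8aS)-4-ethenyl-2-hydroxy-3,4a,8,8-tetramethyl-4a,5,6,7,8,8a-hexahydronaphthalen-1(2H)-one (7α-hydroxy-8-en-6-one) | C=CC1=C(C)[C@H](O)C(=O)[C@H]2C(C)(C)CCC[C@]12C | intermediate
18 | (1S,2S,4aS,8aS)-4-ethenyl-3,4a,8,8-tetramethyl-1,2,4a,5,6,7,8,8a-octahydronaphthalene-1,2-diol (6β,7α-diol) | C=CC1=C(C)[C@H](O)[C@@H](O)[C@H]2C(C)(C)CCC[C@]12C | intermediate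
19 | but-2-yn-1-ol | CC#CCO | starting material
20 | sodium 2,2-bis(2-methoxyethoxy)-3-methyl-1,2-oxaluminacyclopent-3-en-2-uide (cyclic alkenylaluminate) | CC1=CCO[Al-]1(OCCOC)OCCOC.[Na+] | intermediate (not isolated)
21 | (Z)-3-iodobut-2-en-1-ol | C/C(I)=C/CO | intermediate
22 | B-alkyl-9-borabicyclo[3.3.1]nonane from hydroboration of the vinyl group of 18 | C(CB3C4CCCC3CCC4)C1=C(C)[C@H](O)[C@@H](O)[C@H]2C(C)(C)CCC[C@]12C | intermediate (not isolated)
23 | (13Z)-labda-8,13-diene-6β,7α,15-triol | OC/C=C(/C)CCC1=C(C)[C@H](O)[C@@H](O)[C@H]2C(C)(C)CCC[C@]12C | intermediate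
24 | (13Z)-6β-hydroxylabda-8,13-diene-7α,15-diyl diacetate | CC(=O)OC/C=C(/C)CCC1=C(C)[C@H](OC(C)=O)[C@@H](O)[C@H]2C(C)(C)CCC[C@]12C | target

**Step count**
Total: 11 steps. Longest linear sequence: 10 steps (steps 1–8, 10, 11); step 9 is the one-step side branch.

**Three steps most likely to fail**

Step 4 (ring expansion). The risks are poor addition of LiCHBr2 to the hindered, enolisable ketone and competing migration of the C5 methylene. The fallback sets out from 9 and comes back at 12 by the regiospecific Ito–Saegusa sequence. Thermodynamic silylation of 9 (TMSCl, NaI, Et3N, MeCN) gives the tetrasubstituted trimethylsilyl enol ether of 9 F1. Cyclopropanation with Et2Zn and CH2I2, anti to the vinyl group, gives the siloxycyclopropane F2. FeCl3 in DMF cleaves the internal cyclopropane bond to give the ring-enlarged β-chloro ketone F3. Bu3SnH with AIBN removes the chlorine to give 12; its C3 epimer is equally usable because that carbon becomes sp2 in step 6.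

Step 5 (proposed new acid-catalysed ring A closure). The risks are carbonyl-ene or Prins diversion and acid damage to the vinyl group. The fallback uses known Mukaiyama–Reetz α-tert-alkylation, sets out from 12 and comes back at 13. HCl gas in CH2Cl2 at −78 °C adds to the trisubstituted alkene only and gives the tertiary chloride F4. TMSOTf and Et3N give the enol silanes, including the C5=C6 trimethylsilyl enol ether F5. TiCl4 at −78 °C ionises the chloride and closes ring A from F5. The regioisomeric enol silane cannot cyclise, returns F4 on work-up and is recycled. A short NaOMe/MeOH equilibration secures the trans ring fusion of 13.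

Step 7 (trienolate formation and oxygenation). The risks are competing deprotonation at C5, oxygenation at C9 or the vinyl terminus, and isomerisation of the vinyl group to an ethylidene dienone. The fallback sets out from 15 and comes back at 17. Nucleophilic epoxidation (H2O2, NaOH, MeOH) from the α face gives the 7α,8α-epoxy ketone F6. TMSOTf and DBU then isomerise the epoxide to the allylic silyl ether by opening at tertiary C8 and removing the allylic C9–H, giving the 7α-trimethylsilyloxy-8-en-6-one F7. K2CO3 in MeOH frees 17.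

**Further compounds**
F1 | step 4 | tetrasubstituted trimethylsilyl enol ether of 9 (C1=C2 enol ether bearing the 2-methyl) | C=C[C@H]1C(C)=C(O[Si](C)(C)C)C[C@]1(C)CCC=C(C)C
F2 | step 4 | 1-(trimethylsilyloxy)bicyclo[3.1.0]hexane from cyclopropanation of F1 (CH2 anti to vinyl) | C=C[C@H]1[C@]2(C)C[C@]2(O[Si](C)(C)C)C[C@]1(C)CCC=C(C)C
F3 | step 4 | 3-chloro-3,5-dimethyl-5-(4-methylpent-3-en-1-yl)-4-vinylcyclohexan-1-one (both C3 epimers) | C=C[C@H]1C(C)(Cl)CC(=O)C[C@]1(C)CCC=C(C)C
F4 | step 5 | (3R,4S,5S)-5-(4-chloro-4-methylpentyl)-3,5-dimethyl-4-vinylcyclohexan-1-one | C=C[C@H]1[C@H](C)CC(=O)C[C@]1(C)CCCC(C)(C)Cl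
F5 | step 5 | C5=C6 trimethylsilyl enol ether of F4 (enol double bond toward the quaternary carbon) | C=C[C@H]1[C@H](C)CC(O[Si](C)(C)C)=C[C@]1(C)CCCC(C)(C)Cl
F6 | step 7 | 7α,8α-epoxide of 15 (labdane numbering) | C=C[C@H]1[C@]3(C)O[C@@H]3C(=O)[C@H]2C(C)(C)CCC[C@]12C
F7 | step 7 | 7α-trimethylsilyl ether of 17 | C=CC1=C(C)[C@H](O[Si](C)(C)C)C(=O)[C@H]2C(C)(C)CCC[C@]12C
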